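**Retrosynthetic overview**

1. Target 21 ⇒ axial alcohol 19 (C4–O ester by Mitsunobu inversion) ⇒ ketone 18 ⇒ silyl enol ether 17 ⇒ cycloadduct 16 (C7 isopropenyl from acetyl).
2. Key disconnection: bonds C3a–C7a and C6–C7 of 16 by an intramolecular Diels–Alder reaction of acyclic 15. In 15 the 2-silyloxydiene C3a=C4(OTBS)–C5=C6 and the (Z)-β-acyloxy enone C7=C7a are joined only by the ester O1–C2(=O)–C3.
3. Enabling feature: the γ-lactone atoms O1–C2(=O)–C3 of the target are a ready-made three-atom tether from C7a to C3a. The C4 oxygen is the diene donor, the C7 isopropenyl is a masked acetyl acceptor, and the quaternary C3 (CH3, OAc) biases the tether conformation and the diene face.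
4. 15 ⇐ vinylation of the carboxylate of 11 with (Z)-iodoenone 13; the C3 stereocentre comes from a bis(oxazoline)–Cu(OTf)2 Mukaiyama aldol of enolsilane 5 with tert-butyl pyruvate 6; dienone 4 comes from vinylogous ester 1.
5. Ring order: the cyclohexane ring (C3a–C4–C5–C6–C7–C7a) and the γ-lactone ring close together in step 9; no ring exists before it.

Key step: step 9

Remark: bicyclic compounds carry 1-benzofuran-2-one locants (O1, C2, C3, C3a, C4–C7, C7a); 1, 2, 6, 12 and 20 are taken to be commercial, and the (S,S) ligand is taken to give the (2S) aldol as with other methyl ketone enolsilanes.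

**Route**

Step 1
Reactants: 1 (3E)-4-methoxypent-3-en-2-one; 2 vinylmagnesium bromide
Product: 4 (3E)-4-methylhexa-3,5-dien-2-one, via tertiary dienyl carbinol 3 (not isolated)
Conditions: THF, −78 → 0 °C; then 1 M HCl, 0 °C → rt
Reagents that add atoms: water, O
Why: Stork–Danheiser transposition: 1,2-addition of the Grignard reagent to the vinylogous ester, then acid hydrolysis and dehydration, should give the β,β-disubstituted dienone, with the (3E) isomer (methyl, not vinyl, syn to acetyl) expected as the thermodynamically preferred one.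

Step 2
Reactants: 4 (3E)-4-methylhexa-3,5-dien-2-one
Product: 5 (3E)-4-methyl-2-(trimethylsilyloxy)hexa-1,3,5-triene
Conditions: LiN(i-Pr)2, THF, −78 °C; Me3SiCl, Et3N, −78 → 0 °C
Reagents that add atoms: chlorotrimethylsilane, C[Si](C)(C)Cl
Why: Kinetic silyl enol ether formation: deprotonation at the α′-methyl group and O-silylation should give the cross-conjugated 2-silyloxytriene without touching the 3E double bond.

Step 3
Reactants: 5 (3E)-4-methyl-2-(trimethylsilyloxy)hexa-1,3,5-triene; 6 tert-butyl 2-oxopropanoate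
Product: 8 tert-butyl (2S,5E)-2-hydroxy-2,6-dimethyl-4-oxoocta-5,7-dienoate, via trimethylsilyl ether 7 (not isolated)
Conditions: Cu(OTf)2 (10 mol %), (S,S)-t-Bu-box (11 mol %), THF, −78 °C; then 1 M HCl, THF, 0 °C
Reagents that add atoms: none
Why: Enantioselective Mukaiyama aldol addition to a chelated pyruvate ester: the tert-butyl groups of the ligand should shield one face of the square-planar chelate, so the quaternary carbinol centre (the later C3) is expected as (S).

Step 4
Reactants: 8 tert-butyl (2S,5E)-2-hydroxy-2,6-dimethyl-4-oxoocta-5,7-dienoate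
Product: 9 tert-butyl (2S,5E)-2-(acetyloxy)-2,6-dimethyl-4-oxoocta-5,7-dienoate
Conditions: Ac2O (3 equiv), Sc(OTf)3 (2 mol %), MeCN, −20 °C
Reagents that add atoms: acetic anhydride, CC(=O)OC(C)=O
Why: Sc(OTf)3-catalysed acetylation of a tertiary alcohol under non-basic conditions, chosen to avoid retro-aldol cleavage or β-elimination of the ketol; no stereocentre is touched.

Step 5
Reactants: 9 tert-butyl (2S,5E)-2-(acetyloxy)-2,6-dimethyl-4-oxoocta-5,7-dienoate
Product: 10 (2S,5E)-2-(acetyloxy)-2,6-dimethyl-4-oxoocta-5,7-dienoic acid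
Conditions: CF3CO2H–CH2Cl2 (1:4), 0 °C
Reagents that add atoms: none
Why: Acidolysis of the tert-butyl ester (loss of 2-methylpropene) should leave the tertiary acetate and the dienone intact.

Step 6
Reactants: 10 (2S,5E)-2-(acetyloxy)-2,6-dimethyl-4-oxoocta-5,7-dienoic acid
Product: 11 tert-butyldimethylsilyl (2S,3Z,5E)-2-(acetyloxy)-4-[(tert-butyldimethylsilyl)oxy]-2,6-dimethylocta-3,5,7-trienoate
Conditions: t-BuMe2SiOTf (2.4 equiv), then Et3N (3 equiv), CH2Cl2, −78 → 0 °C; non-aqueous work-up
Reagents that add atoms: tert-butyldimethylsilyl trifluoromethanesulfonate, CC(C)(C)[Si](C)(C)OS(=O)(=O)C(F)(F)F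
Why: Soft enolisation with silyl triflate and amine: the acid becomes the silyl ester and the ketone is enolised toward its CH2 group, the (3Z) geometry (quaternary carbon cis to OSi) following from minimised allylic strain, and adding the triflate before the amine should suppress E1cB loss of acetate.

Step 7
Reactants: 12 but-3-yn-2-one
Product: 13 (3Z)-4-iodobut-3-en-2-one
Conditions: NaI, AcOH, rt
Reagents that add atoms: sodium iodide, [Na+].[I-]
Why: Conjugate hydroiodination of the ynone by anti addition under kinetic control should give the (Z)-β-iodoenone.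

Step 8
Reactants: 11 tert-butyldimethylsilyl (2S,3Z,5E)-2-(acetyloxy)-4-[(tert-butyldimethylsilyl)oxy]-2,6-dimethylocta-3,5,7-trienoate; 13 (3Z)-4-iodobut-3-en-2-one
Product: 15 (1Z)-3-oxobut-1-en-1-yl (2S,3Z,5E)-2-(acetyloxy)-4-[(tert-butyldimethylsilyl)oxy]-2,6-dimethylocta-3,5,7-trienoate, via potassium carboxylate 14 (not isolated)
Conditions: KHCO3 (1.0 equiv), THF–H2O, 0 °C; evaporate (PhMe azeotrope); 13, 18-crown-6 (cat.), DMF, −20 → 0 °C
Reagents that add atoms: none
Why: Hydrolysis of the labile silyl ester, then nucleophilic vinylic substitution (addition–elimination) of the carboxylate on the β-iodoenone, which with a good leaving group should proceed with retention and give the (Z)-enol ester while the silyl dienol ether survives.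

Step 9
Reactants: 15 (1Z)-3-oxobut-1-en-1-yl (2S,3Z,5E)-2-(acetyloxy)-4-[(tert-butyldimethylsilyl)oxy]-2,6-dimethylocta-3,5,7-trienoate
Product: 16 (3S,3aS,6R,7R,7aS)-7-acetyl-4-[(tert-butyldimethylsilyl)oxy]-6-ethenyl-3,6-dimethyl-2-oxo-2,3,3a,6,7,7a-hexahydro-1-benzofuran-3-yl acetate
Conditions: PhMe (0.005 M), BHT (cat.), 110 °C, sealed tube
Reagents that add atoms: none
Why: On heating, 15 should undergo a thermal, asynchronous but concerted intramolecular [4+2] cycloaddition (type 1 intramolecular Diels–Alder) in which the electron-rich 2-silyloxydiene C3a=C4(OTBS)–C5=C6 adds to the tethered (Z)-β-acyloxy enone C7=C7a, the C3a–C7a bond (nucleophilic diene terminus to enone β-carbon) running ahead of the C6–C7 bond. The closest known reaction types are ester-tethered intramolecular Diels–Alder reactions of 1,3,8-nonatrienes and enone cycloadditions of 2-silyloxy-1,3-dienes. The cyclohexene ring closes in the [4+2] mode and the γ-lactone closes at the same time as the tether ring through the C3a–C7a bond, cis-fused because the three-atom tether O1–C2(=O)–C3 spans a cis junction far more easily than a trans one. C3a and C6 follow from suprafacial addition to the (3Z,5E)-diene (tether and vinyl outside, methyl inside), and C7 and C7a follow from the (Z)-dienophile (acetyl cis to O1) in its endo orientation, which places acetyl and O1 cis to the vinyl group and to C3. The absolute sense comes from the C3 stereocentre: with the tether turned toward the dienophile, the acetoxy group should take the inside position next to the C4 silyloxy group and the methyl group the anti position (allylic 1,3-strain), so only one diene face is open. The step needs periselectivity for the silyloxydiene over the terminal 1,3-diene and endo over exo addition; the short tether, the donor–acceptor match and the quaternary C3 (gem-disubstituent effect on the s-cis ester conformer) should secure both.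

Step 10
Reactants: 16 (3S,3aS,6R,7R,7aS)-7-acetyl-4-[(tert-butyldimethylsilyl)oxy]-6-ethenyl-3,6-dimethyl-2-oxo-2,3,3a,6,7,7a-hexahydro-1-benzofuran-3-yl acetate
Product: 17 (3S,3aS,6S,7R,7aR)-4-[(tert-butyldimethylsilyl)oxy]-6-ethenyl-3,6-dimethyl-2-oxo-7-(prop-1-en-2-yl)-2,3,3a,6,7,7a-hexahydro-1-benzofuran-3-yl acetate
Conditions: Cp2Ti(μ-CH2)(μ-Cl)AlMe2 (1.2 equiv), pyridine (cat.), THF–PhMe, −40 → 0 °C
Reagents that add atoms: Tebbe reagent Cp2Ti(μ-CH2)(μ-Cl)AlMe2, C[Al-]1(C)C[Ti](C2C=CC=C2)(C2C=CC=C2)[Cl+]1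
Why: Tebbe methylenation of the ketone is faster than attack on the lactone, the acetate or the silyl enol ether and is non-basic, so the C7 stereocentre α to the ketone and the β-acyloxy group should survive.

Step 11
Reactants: 17 (3S,3aS,6S,7R,7aR)-4-[(tert-butyldimethylsilyl)oxy]-6-ethenyl-3,6-dimethyl-2-oxo-7-(prop-1-en-2-yl)-2,3,3a,6,7,7a-hexahydro-1-benzofuran-3-yl acetate
Product: 18 (3S,3aS,6S,7R,7aR)-6-ethenyl-3,6-dimethyl-2,4-dioxo-7-(prop-1-en-2-yl)octahydro-1-benzofuran-3-yl acetate
Conditions: HF·pyridine, THF, 0 °C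
Reagents that add atoms: none
Why: Protodesilylation of the silyl enol ether under non-basic conditions should unveil the C4 ketone without β-elimination of the lactone oxygen or the acetate and without epimerising C3a.

Step 12
Reactants: 18 (3S,3aS,6S,7R,7aR)-6-ethenyl-3,6-dimethyl-2,4-dioxo-7-(prop-1-en-2-yl)octahydro-1-benzofuran-3-yl acetate
Product: 19 (3S,3aS,4S,6S,7R,7aR)-6-ethenyl-4-hydroxy-3,6-dimethyl-2-oxo-7-(prop-1-en-2-yl)octahydro-1-benzofuran-3-yl acetate
Conditions: LiBH(s-Bu)3 (1.1 equiv), THF, −78 °C; AcOH quench at −78 °C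
Reagents that add atoms: none
Why: Diastereoselective ketone reduction with a bulky trialkylborohydride: in the chair with the C3a and C7 substituents equatorial, the C7a oxygen and the C6 vinyl group are both axial and block the axial path at C4, so hydride should attack equatorially and give the axial (4S) alcohol.

Step 13
Reactants: 19 (3S,3aS,4S,6S,7R,7aR)-6-ethenyl-4-hydroxy-3,6-dimethyl-2-oxo-7-(prop-1-en-2-yl)octahydro-1-benzofuran-3-yl acetate; 20 3-methylbut-3-enoic acid
Product: 21 (3S,3aS,4R,6S,7R,7aR)-3-(acetyloxy)-6-ethenyl-3,6-dimethyl-2-oxo-7-(prop-1-en-2-yl)octahydro-1-benzofuran-4-yl 3-methylbut-3-enoate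
Conditions: PPh3, DIAD, PhMe–THF, 0 °C → rt
Reagents that add atoms: none
Why: Mitsunobu esterification: SN2 displacement of the activated axial alcohol by the carboxylate should give the equatorial (4R) ester with inversion, and the neutral conditions should keep the β,γ-unsaturated acid from isomerising into conjugation.

**Compound list**

1 | (3E)-4-methoxypent-3-en-2-one | CC(=O)/C=C(\C)OC | starting material
2 | vinylmagnesium bromide | C=C[Mg]Br | starting material
3 | (4E)-5-methoxy-3-methylhexa-1,4-dien-3-ol (racemic, formed as its magnesium alkoxide) | C=CC(C)(O)/C=C(\C)OC | intermediate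
4 | (3E)-4-methylhexa-3,5-dien-2-one | CC(=O)/C=C(\C)C=C | intermediate
5 | (3E)-4-methyl-2-(trimethylsilyloxy)hexa-1,3,5-triene | C=C(O[Si](C)(C)C)/C=C(\C)C=C | intermediate
6 | tert-butyl 2-oxopropanoate (tert-butyl pyruvate) | CC(=O)C(=O)OC(C)(C)C | starting material
7 | tert-butyl (2S,5E)-2,6-dimethyl-4-oxo-2-(trimethylsilyloxy)octa-5,7-dienoate | CC(C)(C)OC(=O)[C@@](C)(O[Si](C)(C)C)CC(=O)/C=C(\C)C=C | intermediate
8 | tert-butyl (2S,5E)-2-hydroxy-2,6-dimethyl-4-oxoocta-5,7-dienoate | CC(C)(C)OC(=O)[C@@](C)(O)CC(=O)/C=C(\C)C=C | intermediate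
9 | tert-butyl (2S,5E)-2-(acetyloxy)-2,6-dimethyl-4-oxoocta-5,7-dienoate | CC(C)(C)OC(=O)[C@@](C)(OC(C)=O)CC(=O)/C=C(\C)C=C | intermediate
10 | (2S,5E)-2-(acetyloxy)-2,6-dimethyl-4-oxoocta-5,7-dienoic acid | OC(=O)[C@@](C)(OC(C)=O)CC(=O)/C=C(\C)C=C | intermediate
11 | tert-butyldimethylsilyl (2S,3Z,5E)-2-(acetyloxy)-4-[(tert-butyldimethylsilyl)oxy]-2,6-dimethylocta-3,5,7-trienoate | CC(C)(C)[Si](C)(C)OC(=O)[C@@](C)(OC(C)=O)/C=C(\O[Si](C)(C)C(C)(C)C)/C=C(\C)/C=C | intermediate
12 | but-3-yn-2-one | CC(=O)C#C | starting material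
13 | (3Z)-4-iodobut-3-en-2-one | CC(=O)/C=C\I | intermediate
14 | potassium (2S,3Z,5E)-2-(acetyloxy)-4-[(tert-butyldimethylsilyl)oxy]-2,6-dimethylocta-3,5,7-trienoate | [K+].[O-]C(=O)[C@@](C)(OC(C)=O)/C=C(\O[Si](C)(C)C(C)(C)C)/C=C(\C)/C=C | intermediate
15 | (1Z)-3-oxobut-1-en-1-yl (2S,3Z,5E)-2-(acetyloxy)-4-[(tert-butyldimethylsilyl)oxy]-2,6-dimethylocta-3,5,7-trienoate | CC(=O)/C=C\OC(=O)[C@@](C)(OC(C)=O)/C=C(\O[Si](C)(C)C(C)(C)C)/C=C(\C)/C=C | intermediate
16 | (3S,3aS,6R,7R,7aS)-7-acetyl-4-[(tert-butyldimethylsilyl)oxy]-6-ethenyl-3,6-dimethyl-2-oxo-2,3,3a,6,7,7a-hexahydro-1-benzofuran-3-yl acetate | C=C[C@]1(C)C=C(O[Si](C)(C)C(C)(C)C)[C@H]2[C@H](OC(=O)[C@@]2(C)OC(C)=O)[C@@H]1C(C)=O | intermediate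
17 | (3S,3aS,6S,7R,7aR)-4-[(tert-butyldimethylsilyl)oxy]-6-ethenyl-3,6-dimethyl-2-oxo-7-(prop-1-en-2-yl)-2,3,3a,6,7,7a-hexahydro-1-benzofuran-3-yl acetate | C=C[C@]1(C)C=C(O[Si](C)(C)C(C)(C)C)[C@H]2[C@H](OC(=O)[C@@]2(C)OC(C)=O)[C@@H]1C(=C)C | intermediate
18 | (3S,3aS,6S,7R,7aR)-6-ethenyl-3,6-dimethyl-2,4-dioxo-7-(prop-1-en-2-yl)octahydro-1-benzofuran-3-yl acetate | C=C[C@]1(C)CC(=O)[C@H]2[C@H](OC(=O)[C@@]2(C)OC(C)=O)[C@@H]1C(=C)C | intermediate
19 | (3S,3aS,4S,6S,7R,7aR)-6-ethenyl-4-hydroxy-3,6-dimethyl-2-oxo-7-(prop-1-en-2-yl)octahydro-1-benzofuran-3-yl acetate | C=C[C@]1(C)C[C@H](O)[C@H]2[C@H](OC(=O)[C@@]2(C)OC(C)=O)[C@@H]1C(=C)C | intermediate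
20 | 3-methylbut-3-enoic acid | C=C(C)CC(=O)O | starting material
21 | (3S,3aS,4R,6S,7R,7aR)-3-(acetyloxy)-6-ethenyl-3,6-dimethyl-2-oxo-7-(prop-1-en-2-yl)octahydro-1-benzofuran-4-yl 3-methylbut-3-enoate | C=C[C@]1(C)C[C@@H](OC(=O)CC(=C)C)[C@H]2[C@H](OC(=O)[C@@]2(C)OC(C)=O)[C@@H]1C(=C)C | target

**Step count and risks**

Total step count: 13. Longest linear sequence: 12 steps (steps 1–6 and 8–13, from 1); step 7 is a one-step side branch.

Steps most likely to fail:

- **Step 9.** The cycloaddition may stall, because the ester must reach its s-cis conformer and the diene terminus C6 carries an inside methyl group, so that thermal loss of the silyl enol ether or acyl transfer could overtake ring closure. The fallback forms the two bonds intermolecularly with an alkyne and closes the lactone afterwards. It sets out from 11: a Diels–Alder reaction of 11 with but-3-yn-2-one 12 (PhMe, 80–110 °C) should give the cyclohexa-2,5-dienyl silyl ester F1. Hydrolysis of the silyl ester (THF–H2O, 0 °C) should give the acid F2. DBU-catalysed conjugate addition of the carboxylate to the enone (5-exo oxa-Michael lactonisation, thermodynamic protonation at C7) then comes back to the route at 16.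

- **Step 8.** The dienol silyl ether may be hydrolysed, or the enol ester may isomerise from Z to E, while the free carboxylate is being vinylated. The fallback reverses the order of tether and diene formation. It sets out from acid 10: its caesium salt (Cs2CO3, DMF, 0 °C) is vinylated with 13 to give the keto enol ester (1Z)-3-oxobut-1-en-1-yl (2S,5E)-2-(acetyloxy)-2,6-dimethyl-4-oxoocta-5,7-dienoate F3. Soft enolisation of the more basic dienone carbonyl (t-BuMe2SiOTf, Et3N, CH2Cl2, −78 °C) then comes back to the route at 15.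

- **Step 13.** The activated axial alcohol may undergo E2 elimination, or the C4 oxygen may attack the lactone carbonyl (translactonisation), instead of SN2 substitution. The fallback sets the C4 configuration by biocatalysis and acylates with retention. It sets out from ketone 18: reduction with a ketoreductase (NADPH-dependent alcohol dehydrogenase selected for the 4R alcohol, glucose and glucose dehydrogenase for cofactor recycling, buffer with DMSO, 30 °C) should give the equatorial alcohol (3S,3aS,4R,6S,7R,7aR)-6-ethenyl-4-hydroxy-3,6-dimethyl-2-oxo-7-(prop-1-en-2-yl)octahydro-1-benzofuran-3-yl acetate F4. Steglich esterification with 20 (EDC·HCl, cat. DMAP, CH2Cl2, −20 °C) then comes back to the route at 21.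

Further compounds
F1 | step 9 | tert-butyldimethylsilyl (2S)-2-(acetyloxy)-2-[(1S,4R)-5-acetyl-2-[(tert-butyldimethylsilyl)oxy]-4-ethenyl-4-methylcyclohexa-2,5-dien-1-yl]propanoate | C=C[C@]1(C)C=C(O[Si](C)(C)C(C)(C)C)[C@@H](C=C1C(C)=O)[C@](C)(OC(C)=O)C(=O)O[Si](C)(C)C(C)(C)C
F2 | step 9 | (2S)-2-(acetyloxy)-2-[(1S,4R)-5-acetyl-2-[(tert-butyldimethylsilyl)oxy]-4-ethenyl-4-methylcyclohexa-2,5-dien-1-yl]propanoic acid | C=C[C@]1(C)C=C(O[Si](C)(C)C(C)(C)C)[C@@H](C=C1C(C)=O)[C@](C)(OC(C)=O)C(=O)O
F3 | step 8 | (1Z)-3-oxobut-1-en-1-yl (2S,5E)-2-(acetyloxy)-2,6-dimethyl-4-oxoocta-5,7-dienoate | CC(=O)/C=C\OC(=O)[C@@](C)(OC(C)=O)CC(=O)/C=C(\C)C=C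
F4 | step 13 | (3S,3aS,4R,6S,7R,7aR)-6-ethenyl-4-hydroxy-3,6-dimethyl-2-oxo-7-(prop-1-en-2-yl)octahydro-1-benzofuran-3-yl acetate | C=C[C@]1(C)C[C@@H](O)[C@H]2[C@H](OC(=O)[C@@]2(C)OC(C)=O)[C@@H]1C(=C)C
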